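## Retrosynthetic overview

1. The γ‑hydroxy‑γ‑lactam and the 13‑membered cyclophane come last, from a 14‑membered β‑keto lactam alcohol: alcohol oxidation, transannular Knoevenagel ring contraction, then tautomerisation/hydration under thermodynamic control.
2. The 14‑membered lactam comes from macrolactamisation of an amino β‑keto ester on the finished decahydrofluorene.
3. Key step: an intramolecular Diels–Alder reaction of an (E)‑enone onto an (E,E)‑triene hung on ring A forms rings B and C together and sets four stereocentres.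
4. The dienophile arm comes from hydrozirconation–acylation of a propargylic aryl ether. The ether is made by SNAr of the alkoxide on a phenylalaninol fluoroarene–Cr(CO)3 complex, and the carbinol centre by Felkin reduction of an ynone.
5. Ring A comes from (S)‑3‑methylcyclohexanone: carbomethoxylation, two dehydrogenation/conjugate‑addition cycles (isobutenyl, then methyl), enol‑phosphate methylation, Li/NH3. Ring order: A (bought) → B + C → 14‑membered lactam → γ‑lactam/13‑membered ring.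

## Assumptions and notation

- (3S)‑3‑Methylcyclohexanone and N‑Boc‑4‑fluoro‑L‑phenylalanine are taken as commercial; the ring‑methyl centre is (S) in the ketone and becomes (R) in the target only through a CIP priority change.
- Simple conjugate bases of compounds already listed are not numbered separately.
- In SMILES, η6‑arene complexes are written as their components joined by dots, and cyclopentadienyl ligands are drawn σ‑bound.
- Shorthand in names: TrCy = (1R,2S,4R,6S)‑2‑[(1E,3E)‑2,4‑dimethylhexa‑1,3,5‑trien‑1‑yl]‑2,4,6‑trimethylcyclohexyl.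
- Shorthand in names: ArN = 4‑{[(4S)‑3‑(tert‑butoxycarbonyl)‑2,2‑dimethyl‑1,3‑oxazolidin‑4‑yl]methyl}phenyl.
- Shorthand in names: Flu = (1R,2S,4aS,4bS,6R,8S,8aR,9S,9aS)‑2‑ethenyl‑2,4,4b,6,8‑pentamethyl‑2,4a,4b,5,6,7,8,8a,9,9a‑decahydro‑1H‑fluorene, acyl group at C‑1, aryloxy group at C‑9; tricycle locants in the text are these fluorene locants.

## Route

Step 1
Reactants: 1 (3S)-3-methylcyclohexan-1-one
Product: 2 methyl (4S)-4-methyl-2-oxocyclohexane-1-carboxylate
Conditions: NaH, (MeO)2CO, THF, reflux; aq. HCl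
Reagents that add atoms: dimethyl carbonate COC(=O)OC
Why: Claisen-type C-acylation under equilibrating conditions goes to the less hindered α-carbon, remote from the methyl-bearing carbon, and touches no stereocentre.

Step 2
Reactants: 2 methyl (4S)-4-methyl-2-oxocyclohexane-1-carboxylate
Product: 5 methyl (4S)-4-methyl-6-oxocyclohex-1-ene-1-carboxylate, via selenide 3 (not isolated), via selenoxide 4 (not isolated)
Conditions: PhSeCl, pyridine, CH2Cl2, 0 °C; then 30% H2O2, 0 °C → rt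
Reagents that add atoms: none
Why: α-Selenenylation of the β-keto ester and selenoxide syn-elimination (the only β-hydrogens are at C-2) give the doubly activated enone.

Step 3
Reactants: 5 methyl (4S)-4-methyl-6-oxocyclohex-1-ene-1-carboxylate
Product: 9 methyl (4S)-4-methyl-2-(2-methylprop-1-en-1-yl)-6-oxocyclohex-1-ene-1-carboxylate, via BrMg enolate 6 (not isolated), via selenide 7 (not isolated), via selenoxide 8 (not isolated)
Conditions: Me2C=CHMgBr, CuBr·SMe2 (10 mol %), THF, −78 °C; PhSeBr, −78 → 0 °C; then 30% H2O2, pyridine, CH2Cl2, 0 °C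
Reagents that add atoms: (2-methylprop-1-en-1-yl)magnesium bromide CC(C)=C[Mg]Br
Why: Copper-catalysed 1,4-addition to the alkylidene β-keto ester, selenenylation of the enolate anti to the new group and selenoxide syn-elimination re-form the enone with the isobutenyl group on the β-carbon; the transient stereocentre is erased.

Step 4
Reactants: 9 methyl (4S)-4-methyl-2-(2-methylprop-1-en-1-yl)-6-oxocyclohex-1-ene-1-carboxylate
Product: 12 methyl (4R,6S)-2,4,6-trimethyl-6-(2-methylprop-1-en-1-yl)cyclohex-1-ene-1-carboxylate, via BrMg enolate 10 (not isolated), via enol phosphate 11 (not isolated)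
Conditions: MeMgBr, CuI (10 mol %), THF, −40 °C; ClP(O)(OEt)2, −40 → 0 °C; then MeMgBr, Fe(acac)3 (5 mol %), THF/NMP, −20 → 0 °C; aq. NH4Cl
Reagents that add atoms: methylmagnesium bromide C[Mg]Br
Why: Copper-catalysed conjugate methylation adds axially, trans to the bought ring methyl, and sets the quaternary carbon (the fully substituted diene terminus blocks 1,6-addition); the enolate is trapped as its enol phosphate and an iron-catalysed Kumada-type coupling installs the second methyl.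

Step 5
Reactants: 12 methyl (4R,6S)-2,4,6-trimethyl-6-(2-methylprop-1-en-1-yl)cyclohex-1-ene-1-carboxylate
Product: 13 methyl (1R,2S,4R,6S)-2,4,6-trimethyl-2-(2-methylprop-1-en-1-yl)cyclohexane-1-carboxylate
Conditions: Li, NH3(l), THF, t-BuOH (1 equiv), −78 °C; NH4Cl; then NaOMe (cat.), MeOH, 65 °C
Reagents that add atoms: none
Why: Dissolving-metal reduction of the enoate protonates the β-carbon so its methyl ends equatorial (the alternative is a 1,3-diaxial Me/Me clash with the quaternary methyl), and methoxide equilibration leaves the ester equatorial; the isolated alkene is inert.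

Step 6
Reactants: 13 methyl (1R,2S,4R,6S)-2,4,6-trimethyl-2-(2-methylprop-1-en-1-yl)cyclohexane-1-carboxylate
Product: 14 methyl (1R,2S,4R,6S)-2,4,6-trimethyl-2-[(1E)-2-methyl-3-oxoprop-1-en-1-yl]cyclohexane-1-carboxylate
Conditions: SeO2, 1,4-dioxane, 90 °C
Reagents that add atoms: selenium dioxide O=[Se]=O
Why: Riley oxidation (ene reaction, then [2,3]-sigmatropic shift of the allylseleninic acid) oxidises only the methyl trans to the ring and gives the (E)-enal.

Step 7
Reactants: 14 methyl (1R,2S,4R,6S)-2,4,6-trimethyl-2-[(1E)-2-methyl-3-oxoprop-1-en-1-yl]cyclohexane-1-carboxylate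
Product: 15 methyl (1R,2S,4R,6S)-2-[(1E,3E)-2,4-dimethyl-5-oxopenta-1,3-dien-1-yl]-2,4,6-trimethylcyclohexane-1-carboxylate
Conditions: Ph3P=C(CH3)CHO, toluene, 110 °C
Reagents that add atoms: 2-(triphenyl-λ5-phosphanylidene)propanal CC(C=O)=P(c1ccccc1)(c1ccccc1)c1ccccc1
Why: Wittig olefination with the stabilised formyl ylide is E-selective and gives the (E,E)-dienal.

Step 8
Reactants: 15 methyl (1R,2S,4R,6S)-2-[(1E,3E)-2,4-dimethyl-5-oxopenta-1,3-dien-1-yl]-2,4,6-trimethylcyclohexane-1-carboxylate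
Product: 16 methyl (1R,2S,4R,6S)-2-[(1E,3E)-2,4-dimethylhexa-1,3,5-trien-1-yl]-2,4,6-trimethylcyclohexane-1-carboxylate
Conditions: Ph3PCH3Br, KOt-Bu, THF, 0 °C
Reagents that add atoms: methyltriphenylphosphonium bromide C[P+](c1ccccc1)(c1ccccc1)c1ccccc1.[Br-]
Why: Wittig methylenation of the conjugated aldehyde completes the triene; the very hindered ester is untouched.

Step 9
Reactants: 16 methyl (1R,2S,4R,6S)-2-[(1E,3E)-2,4-dimethylhexa-1,3,5-trien-1-yl]-2,4,6-trimethylcyclohexane-1-carboxylate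
Product: 17 (1R,2S,4R,6S)-2-[(1E,3E)-2,4-dimethylhexa-1,3,5-trien-1-yl]-2,4,6-trimethylcyclohexane-1-carbaldehyde
Conditions: i-Bu2AlH, toluene, −78 °C; aq. KNaC4H4O6
Reagents that add atoms: none
Why: Half-reduction works because the tetrahedral aluminate of this hindered ester survives at −78 °C; the α-centre is already in its thermodynamic equatorial configuration.

Step 10
Reactants: 17 (1R,2S,4R,6S)-2-[(1E,3E)-2,4-dimethylhexa-1,3,5-trien-1-yl]-2,4,6-trimethylcyclohexane-1-carbaldehyde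
Product: 19 1-TrCy-3-(trimethylsilyl)prop-2-yn-1-one, via Li alkoxide 18 (not isolated)
Conditions: Me3SiC≡CH, n-BuLi, THF, −78 °C; then PhS(Cl)=Nt-Bu, −78 °C → rt
Reagents that add atoms: ethynyltrimethylsilane C#C[Si](C)(C)C
Why: Acetylide 1,2-addition followed by in-flask oxidation of the lithium alkoxide with the sulfinimidoyl chloride (Mukaiyama oxidation) gives the ynone, so that hydride rather than carbon sets the carbinol centre.

Step 11
Reactants: 19 1-TrCy-3-(trimethylsilyl)prop-2-yn-1-one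
Product: 21 (1R)-1-TrCy-prop-2-yn-1-ol, via silylated carbinol 20 (not isolated)
Conditions: LiBH(s-Bu)3, THF, −78 °C; then NaOH, H2O2, MeOH, 0 °C → rt
Reagents that add atoms: none
Why: Felkin–Anh reduction, with the bulky hydride entering anti to the quaternary ring carbon, sets the carbinol centre (future C-9) under control of the adjacent ring stereocentre; the basic peroxide work-up cleaves the C–Si bond.

Step 12
Reactants: 22 N-Boc-4-fluoro-L-phenylalanine
Product: 23 tert-butyl N-[(2S)-1-(4-fluorophenyl)-3-hydroxypropan-2-yl]carbamate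
Conditions: BH3·THF, THF, 0 °C → rt; MeOH
Reagents that add atoms: none
Why: Borane reduces the carboxylic acid chemoselectively and leaves the carbamate and the stereocentre alone.

Step 13
Reactants: 23 tert-butyl N-[(2S)-1-(4-fluorophenyl)-3-hydroxypropan-2-yl]carbamate
Product: 24 tert-butyl (4S)-4-[(4-fluorophenyl)methyl]-2,2-dimethyl-1,3-oxazolidine-3-carboxylate
Conditions: Me2C(OMe)2, PPTS (cat.), toluene, 80 °C
Reagents that add atoms: 2,2-dimethoxypropane COC(C)(C)OC
Why: Acid-catalysed N,O-acetalisation masks NH and OH in one ring.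

Step 14
Reactants: 24 tert-butyl (4S)-4-[(4-fluorophenyl)methyl]-2,2-dimethyl-1,3-oxazolidine-3-carboxylate
Product: 25 Cr(CO)3 complex (η6 on the fluoroarene) of 24
Conditions: Cr(CO)6, n-Bu2O/THF (10:1), 140 °C
Reagents that add atoms: hexacarbonylchromium Cr(CO)6 [Cr].[C-]#[O+].[C-]#[O+].[C-]#[O+].[C-]#[O+].[C-]#[O+].[C-]#[O+]
Why: Thermal ligand exchange gives the arene–Cr(CO)3 complex, which activates the C–F bond for SNAr; the two arene-face diastereomers are inconsequential.

Step 15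
Reactants: 21 (1R)-1-TrCy-prop-2-yn-1-ol; 25 Cr(CO)3 complex of 24
Product: 27 tert-butyl (4S)-4-{[4-({(1R)-1-TrCy-prop-2-yn-1-yl}oxy)phenyl]methyl}-2,2-dimethyl-1,3-oxazolidine-3-carboxylate, via Cr(CO)3 ether complex 26 (not isolated)
Conditions: NaH (1.0 equiv), DMF, 0 °C → rt; then pyridine, 90 °C
Reagents that add atoms: none
Why: Nucleophilic aromatic substitution (addition–elimination) of the hindered alkoxide at the Cr(CO)3-activated C–F carbon forms the aryl ether with retention, since the carbinol C–O bond is never broken; pyridine then displaces the arene from chromium.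

Step 16
Reactants: 27 propargylic aryl ether
Product: 29 methyl (4E,6S)-6-(ArN-oxy)-3-oxo-6-TrCy-hex-4-enoate, via alkenyl-ZrCp2Cl 28 (not isolated)
Conditions: Cp2Zr(H)Cl, CH2Cl2, rt; then MeO2CCH2COCl, CuBr·SMe2 (10 mol %), 0 °C → rt
Reagents that add atoms: methyl 3-chloro-3-oxopropanoate COC(=O)CC(=O)Cl
Why: syn-Hydrozirconation puts zirconium on the terminal carbon faster than it touches the diene, and copper-catalysed acylation of the alkenylzirconocene retains the E geometry, giving the enone β-keto ester dienophile.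

Step 17
Reactants: 29 methyl (4E,6S)-6-(ArN-oxy)-3-oxo-6-TrCy-hex-4-enoate
Product: 30 methyl 3-[9-(ArN-oxy)-Flu-1-yl]-3-oxopropanoate
Conditions: toluene (5 mM), BHT, 110 °C
Reagents that add atoms: none
Why: Intramolecular Diels–Alder reaction through the endo (ketone under diene) transition state, with the tether held trans-diequatorial on the ring A chair, gives the trans-anti-trans decahydrofluorene; the (E)-enone and (E,E)-diene geometries translate into C-1, C-2, C-4a and C-9a, and the Z-methyl of the diene is expected to gear against the axial 4b-methyl instead of sliding under ring A.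

Step 18
Reactants: 30 methyl 3-[9-(ArN-oxy)-Flu-1-yl]-3-oxopropanoate
Product: 31 methyl 3-(9-{4-[(2S)-2-amino-3-hydroxypropyl]phenoxy}-Flu-1-yl)-3-oxopropanoate
Conditions: TFA, CH2Cl2, H2O (5 equiv), 0 °C; aq. NaHCO3
Reagents that add atoms: none
Why: Acidolysis removes the Boc group (loss of isobutene and CO2) and hydrolyses the N,O-acetal; the ring alkenes and the β-keto ester tolerate brief cold acid.

Step 19
Reactants: 31 methyl 3-(9-{4-[(2S)-2-amino-3-hydroxypropyl]phenoxy}-Flu-1-yl)-3-oxopropanoate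
Product: 32 14-membered β-keto lactam of 31 (amide between the side-chain nitrogen and the propanoate carbonyl; CH2OH retained)
Conditions: DMAP (cat.), toluene (1 mM), 4 Å sieves, 110 °C
Reagents that add atoms: none
Why: Thermal aminolysis of the β-keto ester (via the acylketene, methanol lost) captured by the amine at high dilution gives the macrolactam, one atom larger and less strained than the final cyclophane; amine beats alcohol.

Step 20
Reactants: 32 14-membered β-keto lactam alcohol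
Product: 35 CNP0450261.1, via amino aldehyde 33 (not isolated), via pyrrolinone 34 (not isolated)
Conditions: Dess–Martin periodinane, CH2Cl2, 0 °C → rt; then Et3N, THF/H2O (4:1), 40 °C
Reagents that add atoms: water O
Why: Alcohol oxidation triggers a transannular Knoevenagel condensation that closes the γ-lactam and contracts the ring to the 13-membered carbocycle; base-mediated tautomerisation to the N-acyl enamine and hydration then give the hydroxy-lactam, whose hemiaminal and acyl-bearing centres equilibrate to the configuration the strained cyclophane prefers (assumed to be the natural one, by analogy with the same lactam in hirsutellone B).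

## Compound list

1 | (3S)-3-methylcyclohexan-1-one | O=C1C[C@@H](C)CCC1 | starting material
2 | methyl (4S)-4-methyl-2-oxocyclohexane-1-carboxylate (keto/enol, C-1 undefined) | COC(=O)C1CC[C@H](C)CC1=O | intermediate
3 | methyl (4S)-4-methyl-2-oxo-1-(phenylselanyl)cyclohexane-1-carboxylate | COC(=O)C1([Se]c2ccccc2)CC[C@H](C)CC1=O | intermediate
4 | methyl (4S)-1-(benzeneseleninyl)-4-methyl-2-oxocyclohexane-1-carboxylate | COC(=O)C1([Se](=O)c2ccccc2)CC[C@H](C)CC1=O | intermediate
5 | methyl (4S)-4-methyl-6-oxocyclohex-1-ene-1-carboxylate | COC(=O)C1=CC[C@H](C)CC1=O | intermediate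
6 | methyl (4S)-2-[(bromomagnesio)oxy]-4-methyl-6-(2-methylprop-1-en-1-yl)cyclohex-1-ene-1-carboxylate (C-6 epimers) | COC(=O)C1=C(O[Mg]Br)C[C@@H](C)CC1C=C(C)C | intermediate
7 | methyl (4S)-4-methyl-2-(2-methylprop-1-en-1-yl)-6-oxo-1-(phenylselanyl)cyclohexane-1-carboxylate | COC(=O)C1([Se]c2ccccc2)C(C=C(C)C)C[C@H](C)CC1=O | intermediate
8 | methyl (4S)-1-(benzeneseleninyl)-4-methyl-2-(2-methylprop-1-en-1-yl)-6-oxocyclohexane-1-carboxylate | COC(=O)C1([Se](=O)c2ccccc2)C(C=C(C)C)C[C@H](C)CC1=O | intermediate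
9 | methyl (4S)-4-methyl-2-(2-methylprop-1-en-1-yl)-6-oxocyclohex-1-ene-1-carboxylate | COC(=O)C1=C(C=C(C)C)C[C@H](C)CC1=O | intermediate
10 | methyl (4S,6S)-2-[(bromomagnesio)oxy]-4,6-dimethyl-6-(2-methylprop-1-en-1-yl)cyclohex-1-ene-1-carboxylate | COC(=O)C1=C(O[Mg]Br)C[C@@H](C)C[C@]1(C=C(C)C)C | intermediate
11 | methyl (4S,6S)-2-[(diethoxyphosphoryl)oxy]-4,6-dimethyl-6-(2-methylprop-1-en-1-yl)cyclohex-1-ene-1-carboxylate | COC(=O)C1=C(OP(=O)(OCC)OCC)C[C@@H](C)C[C@]1(C=C(C)C)C | intermediate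
12 | methyl (4R,6S)-2,4,6-trimethyl-6-(2-methylprop-1-en-1-yl)cyclohex-1-ene-1-carboxylate | COC(=O)C1=C(C)C[C@@H](C)C[C@]1(C=C(C)C)C | intermediate
13 | methyl (1R,2S,4R,6S)-2,4,6-trimethyl-2-(2-methylprop-1-en-1-yl)cyclohexane-1-carboxylate | COC(=O)[C@@H]1[C@@H](C)C[C@@H](C)C[C@]1(C=C(C)C)C | intermediate
14 | methyl (1R,2S,4R,6S)-2,4,6-trimethyl-2-[(1E)-2-methyl-3-oxoprop-1-en-1-yl]cyclohexane-1-carboxylate | COC(=O)[C@@H]1[C@@H](C)C[C@@H](C)C[C@]1(/C=C(\C)C=O)C | intermediate
15 | methyl (1R,2S,4R,6S)-2-[(1E,3E)-2,4-dimethyl-5-oxopenta-1,3-dien-1-yl]-2,4,6-trimethylcyclohexane-1-carboxylate | COC(=O)[C@@H]1[C@@H](C)C[C@@H](C)C[C@]1(/C=C(C)/C=C(\C)C=O)C | intermediate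
16 | methyl (1R,2S,4R,6S)-2-[(1E,3E)-2,4-dimethylhexa-1,3,5-trien-1-yl]-2,4,6-trimethylcyclohexane-1-carboxylate | COC(=O)[C@@H]1[C@@H](C)C[C@@H](C)C[C@]1(/C=C(C)/C=C(\C)C=C)C | intermediate
17 | (1R,2S,4R,6S)-2-[(1E,3E)-2,4-dimethylhexa-1,3,5-trien-1-yl]-2,4,6-trimethylcyclohexane-1-carbaldehyde | O=C[C@@H]1[C@@H](C)C[C@@H](C)C[C@]1(/C=C(C)/C=C(\C)C=C)C | intermediate
18 | lithium 1-TrCy-3-(trimethylsilyl)prop-2-yn-1-olate (both C-1 epimers) | [Li]OC(C#C[Si](C)(C)C)[C@@H]1[C@@H](C)C[C@@H](C)C[C@]1(/C=C(C)/C=C(\C)C=C)C | intermediate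
19 | 1-TrCy-3-(trimethylsilyl)prop-2-yn-1-one | C[Si](C)(C)C#CC(=O)[C@@H]1[C@@H](C)C[C@@H](C)C[C@]1(/C=C(C)/C=C(\C)C=C)C | intermediate
20 | (1R)-1-TrCy-3-(trimethylsilyl)prop-2-yn-1-ol | C[Si](C)(C)C#C[C@H](O)[C@@H]1[C@@H](C)C[C@@H](C)C[C@]1(/C=C(C)/C=C(\C)C=C)C | intermediate
21 | (1R)-1-TrCy-prop-2-yn-1-ol | C#C[C@H](O)[C@@H]1[C@@H](C)C[C@@H](C)C[C@]1(/C=C(C)/C=C(\C)C=C)C | intermediate
22 | (2S)-2-[(tert-butoxycarbonyl)amino]-3-(4-fluorophenyl)propanoic acid (N-Boc-4-fluoro-L-phenylalanine) | CC(C)(C)OC(=O)N[C@@H](Cc1ccc(F)cc1)C(=O)O | starting material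
23 | tert-butyl N-[(2S)-1-(4-fluorophenyl)-3-hydroxypropan-2-yl]carbamate | CC(C)(C)OC(=O)N[C@@H](Cc1ccc(F)cc1)CO | intermediate
24 | tert-butyl (4S)-4-[(4-fluorophenyl)methyl]-2,2-dimethyl-1,3-oxazolidine-3-carboxylate | CC(C)(C)OC(=O)N1[C@@H](Cc2ccc(F)cc2)COC1(C)C | intermediate
25 | tricarbonyl(η6-arene)chromium complex of 24, Cr(CO)3 on the fluorophenyl ring | CC(C)(C)OC(=O)N1[C@@H](Cc2ccc(F)cc2)COC1(C)C.[Cr].[C-]#[O+].[C-]#[O+].[C-]#[O+] | intermediate
26 | tricarbonyl(η6-arene)chromium complex of 27, Cr(CO)3 on the aryloxy ring | C#C[C@H](Oc1ccc(C[C@H]2COC(C)(C)N2C(=O)OC(C)(C)C)cc1)[C@@H]1[C@@H](C)C[C@@H](C)C[C@]1(/C=C(C)/C=C(\C)C=C)C.[Cr].[C-]#[O+].[C-]#[O+].[C-]#[O+] | intermediate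
27 | tert-butyl (4S)-4-{[4-({(1R)-1-TrCy-prop-2-yn-1-yl}oxy)phenyl]methyl}-2,2-dimethyl-1,3-oxazolidine-3-carboxylate | C#C[C@H](Oc1ccc(C[C@H]2COC(C)(C)N2C(=O)OC(C)(C)C)cc1)[C@@H]1[C@@H](C)C[C@@H](C)C[C@]1(/C=C(C)/C=C(\C)C=C)C | intermediate
28 | chlorobis(cyclopentadienyl)[(1E)-3-(ArN-oxy)-3-TrCy-prop-1-en-1-yl]zirconium, ether carbon as in 27 | Cl[Zr](C1C=CC=C1)(C1C=CC=C1)/C=C/[C@H](Oc1ccc(C[C@H]2COC(C)(C)N2C(=O)OC(C)(C)C)cc1)[C@@H]1[C@@H](C)C[C@@H](C)C[C@]1(/C=C(C)/C=C(\C)C=C)C | intermediate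
29 | methyl (4E,6S)-6-(ArN-oxy)-3-oxo-6-TrCy-hex-4-enoate | COC(=O)CC(=O)/C=C/[C@H](Oc1ccc(C[C@H]2COC(C)(C)N2C(=O)OC(C)(C)C)cc1)[C@@H]1[C@@H](C)C[C@@H](C)C[C@]1(/C=C(C)/C=C(\C)C=C)C | intermediate
30 | methyl 3-[9-(ArN-oxy)-Flu-1-yl]-3-oxopropanoate | C=C[C@@]1(C)C=C(C)[C@@H]2[C@@H]([C@H]1C(=O)CC(=O)OC)[C@H](Oc1ccc(C[C@H]3COC(C)(C)N3C(=O)OC(C)(C)C)cc1)[C@@H]1[C@@H](C)C[C@@H](C)C[C@]12C | intermediate
31 | methyl 3-(9-{4-[(2S)-2-amino-3-hydroxypropyl]phenoxy}-Flu-1-yl)-3-oxopropanoate | C=C[C@@]1(C)C=C(C)[C@@H]2[C@@H]([C@H]1C(=O)CC(=O)OC)[C@H](Oc1ccc(C[C@H](N)CO)cc1)[C@@H]1[C@@H](C)C[C@@H](C)C[C@]12C | intermediate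
32 | 14-membered β-keto lactam of 31: side-chain N acylated by the propanoate carbonyl, (S)-CH(CH2OH) retained, Flu core unchanged | C=C[C@@]1(C)C=C(C)[C@@H]2[C@@H]3[C@H](Oc4ccc(cc4)C[C@@H](CO)NC(=O)CC(=O)[C@H]31)[C@@H]1[C@@H](C)C[C@@H](C)C[C@]12C | intermediate
33 | aldehyde of 32 (CH2OH oxidised to CHO) | C=C[C@@]1(C)C=C(C)[C@@H]2[C@@H]3[C@H](Oc4ccc(cc4)C[C@@H](C=O)NC(=O)CC(=O)[C@H]31)[C@@H]1[C@@H](C)C[C@@H](C)C[C@]12C | intermediate
34 | Knoevenagel product of 33: (5S)-3-acyl-5-benzyl-1,5-dihydro-2H-pyrrol-2-one embedded in the 13-membered cyclophane | C=C[C@@]1(C)C=C(C)[C@@H]2[C@@H]3[C@H](Oc4ccc(cc4)C[C@H]4C=C(C(=O)N4)C(=O)[C@H]31)[C@@H]1[C@@H](C)C[C@@H](C)C[C@]12C | intermediate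
35 | CNP0450261.1 (hydroxy-γ-lactam para-cyclophane on the Flu core) | C=C[C@@]1(C)C=C(C)[C@@H]2[C@@H]3[C@H](Oc4ccc(cc4)C[C@@]4(O)C[C@H](C(=O)N4)C(=O)[C@H]31)[C@@H]1[C@@H](C)C[C@@H](C)C[C@]12C | target

## Step count and risk

Total: 20 steps. Longest linear sequence: 17 steps (steps 1–11 and 15–20); steps 12–14 are the three-step side branch.

The three steps most likely to fail are steps 15, 17 and 19.

Step 15 (aryl ether at the most hindered carbinol, with a free terminal alkyne present). If the SNAr is slow or the acetylide competes, the ether can be made by inversion instead of retention. The fallback sets out from 17. Addition of Me3SiC≡CLi without the oxidation gives mainly the Felkin carbinol (1S)-1-TrCy-3-(trimethylsilyl)prop-2-yn-1-ol F1, the C-1 epimer of 20. A Mitsunobu reaction (PPh3, DIAD, toluene) with the phenol tert-butyl (4S)-4-[(4-hydroxyphenyl)methyl]-2,2-dimethyl-1,3-oxazolidine-3-carboxylate F2 (from commercial N-Boc-L-tyrosinol and 2,2-dimethoxypropane) inverts the propargylic centre and gives the silylated ether tert-butyl (4S)-4-{[4-({(1R)-1-TrCy-3-(trimethylsilyl)prop-2-yn-1-yl}oxy)phenyl]methyl}-2,2-dimethyl-1,3-oxazolidine-3-carboxylate F3. K2CO3 in MeOH removes the silyl group and the route is rejoined at 27.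

Step 17 (facial selectivity of the cycloaddition). The endo transition state of opposite diene face avoids the Me/Me contact between the diene's Z-methyl and the axial 4b-methyl and could compete or win; cis-fused (exo) adducts and 1,5-hydrogen shift of the Z-methyl diene are further risks. The fallback runs the cycloaddition transannularly, after the large ring is closed, as in the biosynthesis where the cyclophane precedes the [4+2] step. It sets out from 29. TFA/CH2Cl2/H2O gives the amino alcohol methyl (4E,6S)-6-{4-[(2S)-2-amino-3-hydroxypropyl]phenoxy}-3-oxo-6-TrCy-hex-4-enoate F4. Heating with DMAP in toluene at 1 mM closes the 14-membered enone lactam F5 (not isolated), in which the aryl ether–amide strap restricts the dienophile conformations. The transannular Diels–Alder reaction then gives the tricycle directly and the route is rejoined at 32. Whether the strap favours the required face is not established.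

Step 19 (macrolactamisation by thermal aminolysis of a methyl β-keto ester). Enaminone formation or oligomers may win. The fallback changes the acyl donor to a thioester that is activated at room temperature by a thiophilic silver salt. It sets out from 27. Hydrozirconation as in step 16, then acylation with t-BuSC(O)CH2COCl, gives S-tert-butyl (4E,6S)-6-(ArN-oxy)-3-oxo-6-TrCy-hex-4-enethioate F6. The Diels–Alder reaction as in step 17 gives S-tert-butyl 3-[9-(ArN-oxy)-Flu-1-yl]-3-oxopropanethioate F7. TFA deprotection gives S-tert-butyl 3-(9-{4-[(2S)-2-amino-3-hydroxypropyl]phenoxy}-Flu-1-yl)-3-oxopropanethioate F8. AgOCOCF3 and Et3N in THF at high dilution close the lactam and the route is rejoined at 32.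

Further compounds
F1 | step 15 | (1S)-1-TrCy-3-(trimethylsilyl)prop-2-yn-1-ol | C[Si](C)(C)C#C[C@@H](O)[C@@H]1[C@@H](C)C[C@@H](C)C[C@]1(/C=C(C)/C=C(\C)C=C)C
F2 | step 15 | tert-butyl (4S)-4-[(4-hydroxyphenyl)methyl]-2,2-dimethyl-1,3-oxazolidine-3-carboxylate | CC(C)(C)OC(=O)N1[C@@H](Cc2ccc(O)cc2)COC1(C)C
F3 | step 15 | tert-butyl (4S)-4-{[4-({(1R)-1-TrCy-3-(trimethylsilyl)prop-2-yn-1-yl}oxy)phenyl]methyl}-2,2-dimethyl-1,3-oxazolidine-3-carboxylate | C[Si](C)(C)C#C[C@H](Oc1ccc(C[C@H]2COC(C)(C)N2C(=O)OC(C)(C)C)cc1)[C@@H]1[C@@H](C)C[C@@H](C)C[C@]1(/C=C(C)/C=C(\C)C=C)C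
F4 | step 17 | methyl (4E,6S)-6-{4-[(2S)-2-amino-3-hydroxypropyl]phenoxy}-3-oxo-6-TrCy-hex-4-enoate | COC(=O)CC(=O)/C=C/[C@H](Oc1ccc(C[C@H](N)CO)cc1)[C@@H]1[C@@H](C)C[C@@H](C)C[C@]1(/C=C(C)/C=C(\C)C=C)C
F5 | step 17 | 14-membered (E)-enone β-keto lactam of F4 (side-chain N acylated by the ester carbonyl; TrCy pendant) | O=C1CC(=O)/C=C/[C@@H]([C@@H]2[C@@H](C)C[C@@H](C)C[C@]2(/C=C(C)/C=C(\C)C=C)C)Oc2ccc(C[C@@H](CO)N1)cc2
F6 | step 19 | S-tert-butyl (4E,6S)-6-(ArN-oxy)-3-oxo-6-TrCy-hex-4-enethioate | CC(C)(C)SC(=O)CC(=O)/C=C/[C@H](Oc1ccc(C[C@H]2COC(C)(C)N2C(=O)OC(C)(C)C)cc1)[C@@H]1[C@@H](C)C[C@@H](C)C[C@]1(/C=C(C)/C=C(\C)C=C)C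
F7 | step 19 | S-tert-butyl 3-[9-(ArN-oxy)-Flu-1-yl]-3-oxopropanethioate | C=C[C@@]1(C)C=C(C)[C@@H]2[C@@H]([C@H]1C(=O)CC(=O)SC(C)(C)C)[C@H](Oc1ccc(C[C@H]3COC(C)(C)N3C(=O)OC(C)(C)C)cc1)[C@@H]1[C@@H](C)C[C@@H](C)C[C@]12C
F8 | step 19 | S-tert-butyl 3-(9-{4-[(2S)-2-amino-3-hydroxypropyl]phenoxy}-Flu-1-yl)-3-oxopropanethioate | C=C[C@@]1(C)C=C(C)[C@@H]2[C@@H]([C@H]1C(=O)CC(=O)SC(C)(C)C)[C@H](Oc1ccc(C[C@H](N)CO)cc1)[C@@H]1[C@@H](C)C[C@@H](C)C[C@]12C
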